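**Retrosynthetic overview**
- Feature: on ring B the ether carbon C6', the carboxyl carbon C1' and the oxygen-bearing C2' are contiguous. Cutting O–C6' and C1'–CO2H together turns ring B into a 3-alkoxybenzyne (triple bond C1'–C6'), the ring A phenoxide and CO2.
- The aryne comes from an o-silylaryl triflate made from catechol (six steps). The nucleophile is a ring A acetal phenol made from creosol (four steps).
- The key step joins the silyl triflate, the ring A phenoxide and CO2, and the new carboxylate is capped in the same flask as its MOM ester.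
- End game: acetal to aldehyde, to the C7 alcohol, to the C7 acetate, then all three MOM groups are removed in one operation.
- No ring is formed: rings A and B are both bought as benzene rings and the target has no stereocentre.

Key step: step 11

Remark on the chemistry: the same aryne results whether silicon sits on C6' and triflate on C1' or the reverse. The precursor therefore carries SiMe3 on C6' and OTf on C1', which lets the two ring B oxygens be differentiated from the first step on catechol; C7 is taken as the benzylic CH2 of ring A.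

**Ring A nucleophile**

Step 1
Reactants: 1 creosol (2-methoxy-4-methylphenol)
Product: 2 2-hydroxy-3-methoxy-5-methylbenzaldehyde
Conditions: MgCl2, Et3N, (CH2O)n, MeCN, reflux; then 1 M HCl
Reagents that add atoms: paraformaldehyde (formaldehyde) C=O
Why: Magnesium-phenoxide-directed ortho-formylation (Casnati–Skattebøl reaction): the chelated phenoxide takes up formaldehyde only at its one free ortho carbon, and a second formaldehyde oxidises the benzylic alkoxide to the aldehyde by hydride transfer.

Step 2
Reactants: 2 2-hydroxy-3-methoxy-5-methylbenzaldehyde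
Product: 3 2,3-dihydroxy-5-methylbenzaldehyde
Conditions: BBr3, CH2Cl2, −78 °C to rt; then H2O
Reagents that add atoms: none
Why: Lewis-acid ether cleavage: BBr3 complexes the aryl methyl ether and bromide removes the methyl group by SN2, while the aldehyde is returned unchanged on aqueous work-up.

Step 3
Reactants: 3 2,3-dihydroxy-5-methylbenzaldehyde
Product: 5 2-hydroxy-3-(methoxymethoxy)-5-methylbenzaldehyde, via disodium 3-formyl-5-methylbenzene-1,2-diolate 4 (not isolated)
Conditions: NaH (2.2 equiv), DMF/THF, 0 °C; then MOMCl (1.0 equiv), 0 °C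
Reagents that add atoms: chloromethyl methyl ether COCCl
Why: Williamson-type O-alkylation of a dianion: in 4 the C2 oxide is delocalised into the formyl group and held in a sodium chelate, so the single equivalent of MOMCl is taken by the more basic C3 oxide.

Step 4
Reactants: 5 2-hydroxy-3-(methoxymethoxy)-5-methylbenzaldehyde
Product: 6 2-(dimethoxymethyl)-6-(methoxymethoxy)-4-methylphenol
Conditions: HC(OMe)3, MeOH, PPTS (cat.), rt; then K2CO3
Reagents that add atoms: trimethyl orthoformate COC(OC)OC; methanol CO
Why: Acid-catalysed acetalisation with orthoformate as dehydrating methanol donor: PPTS at room temperature suffices for acetal formation yet is too mild to solvolyse the aryl MOM ether, and the basic quench keeps the o-hydroxy acetal from reverting.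

**Ring B aryne precursor**

Step 5
Reactants: 7 catechol
Product: 8 2-(methoxymethoxy)phenol
Conditions: MOMCl (1.0 equiv), iPr2NEt, CH2Cl2, 0 °C to rt (catechol 2 equiv)
Reagents that add atoms: chloromethyl methyl ether COCCl
Why: Williamson-type monoalkylation of a symmetrical diol: excess catechol keeps double alkylation low, unreacted catechol washes out with water, and the two ring B oxygens are told apart from here on.

Step 6
Reactants: 8 2-(methoxymethoxy)phenol
Product: 9 2-(methoxymethoxy)phenyl N,N-diethylcarbamate
Conditions: Et2NC(O)Cl, K2CO3, MeCN, reflux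
Reagents that add atoms: N,N-diethylcarbamoyl chloride CCN(CC)C(Cl)=O
Why: O-Carbamoylation of the phenoxide (nucleophilic acyl substitution) puts the strongest ortho-directing group on the oxygen that is to become the triflate.

Step 7
Reactants: 9 2-(methoxymethoxy)phenyl N,N-diethylcarbamate
Product: 11 2-(methoxymethoxy)-6-(trimethylsilyl)phenyl N,N-diethylcarbamate, via C6-lithiated carbamate 10 (not isolated)
Conditions: s-BuLi, TMEDA, THF, −78 °C; then TMSCl, −78 °C to rt
Reagents that add atoms: chlorotrimethylsilane C[Si](C)(C)Cl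
Why: Directed ortho-metalation (Snieckus): the carbamate outranks the MOM ether as directing group and its only free ortho position is C6, and silylation of 10 at −78 °C comes before anionic ortho-Fries rearrangement can set in.

Step 8
Reactants: 11 2-(methoxymethoxy)-6-(trimethylsilyl)phenyl N,N-diethylcarbamate; 12 prenyl bromide (1-bromo-3-methylbut-2-ene)
Product: 14 2-(methoxymethoxy)-3-(3-methylbut-2-en-1-yl)-6-(trimethylsilyl)phenyl N,N-diethylcarbamate, via C3 aryllithium 13 (not isolated)
Conditions: s-BuLi, TMEDA, THF, −78 °C; then CuBr·SMe2 (20 mol%), 12, −78 °C to 0 °C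
Reagents that add atoms: none
Why: Directed ortho-metalation followed by copper-catalysed allylic substitution: with both positions next to the carbamate occupied, the only ring proton beside a directing group is H3 next to the MOM ether, and aryl nucleophile 13 attacks the unhindered primary carbon of 12 (SN2, no allylic transposition).

Step 9
Reactants: 14 2-(methoxymethoxy)-3-(3-methylbut-2-en-1-yl)-6-(trimethylsilyl)phenyl N,N-diethylcarbamate
Product: 15 2-(methoxymethoxy)-3-(3-methylbut-2-en-1-yl)-6-(trimethylsilyl)phenol
Conditions: LiAlH4, THF, 0 °C to reflux; then H2O, aq. NaOH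
Reagents that add atoms: none
Why: Hydride reduction of the aryl carbamate: LiAlH4 adds to the carbamate carbonyl, the aryloxide is expelled and the formamide is reduced on to the amine, while the alkene, the aryl silane and the MOM ether are inert to hydride.

Step 10
Reactants: 15 2-(methoxymethoxy)-3-(3-methylbut-2-en-1-yl)-6-(trimethylsilyl)phenol
Product: 16 2-(methoxymethoxy)-3-(3-methylbut-2-en-1-yl)-6-(trimethylsilyl)phenyl trifluoromethanesulfonate
Conditions: PhNTf2, DBU, MeCN, rt to 40 °C
Reagents that add atoms: N-phenylbis(trifluoromethanesulfonimide) O=S(=O)(N(c1ccccc1)S(=O)(=O)C(F)(F)F)C(F)(F)F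
Why: O-Sulfonylation of the phenoxide with the mild triflyl donor PhNTf2, which triflates hindered 2-silylphenols without acid or fluoride that could desilylate and without touching the MOM ether or the alkene.

**Key step and end game**

Step 11
Reactants: 16 2-(methoxymethoxy)-3-(3-methylbut-2-en-1-yl)-6-(trimethylsilyl)phenyl trifluoromethanesulfonate; 6 2-(dimethoxymethyl)-6-(methoxymethoxy)-4-methylphenol; 17 carbon dioxide
Product: 22 methoxymethyl 6-[2-(dimethoxymethyl)-6-(methoxymethoxy)-4-methylphenoxy]-2-(methoxymethoxy)-3-(3-methylbut-2-en-1-yl)benzoate, via ring A potassium phenoxide 18 (not isolated), via ring B aryne 19 (not isolated), via C1' aryl potassium adduct 20 (not isolated), via potassium carboxylate 21 (not isolated)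
Conditions: 6 (1.5 equiv), KH, 18-crown-6, THF, 0 °C; then CO2 (1 atm), 16, KF, 0 °C to rt; then MOMCl, 0 °C to rt
Reagents that add atoms: chloromethyl methyl ether COCCl
Why: Proposed new method: fluoride attack on silicon of 16 with loss of triflate gives aryne 19 with its triple bond across C1'–C6'; the preformed, proton-free phenoxide 18 adds at C6', the aryl potassium 20 formed at C1' is carboxylated by dissolved CO2 to 21, and MOMCl esterifies the carboxylate. The closest known reactions are the fluoride-mediated O-arylation of phenols by o-silylaryl triflates and the aryne/amine/CO2 three-component synthesis of anthranilic acids under KF/18-crown-6 in THF; pairing an anionic oxygen nucleophile with CO2 is the untested element. No ring is closed and no stereocentre is formed. Regiochemistry is set by the C2' methoxymethoxy group, whose inductive pull distorts the aryne so that the remote carbon C6' is the electrophilic terminus and the charge develops at C1' beside the oxygen, as in other 3-alkoxybenzynes. Carboxylation should win over protonation because the medium holds no acid stronger than THF (phenoxide made with KH, no acetonitrile), and the acetal and MOM groups offer the aryl anion no electrophile, whereas a free aldehyde would be attacked to give a xanthene. The 2,6-disubstituted phenoxide should bind CO2 only weakly and reversibly, so the free phenoxide remains the species that intercepts the aryne, and its excess keeps the product carboxylate from competing for aryne.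

Step 12
Reactants: 22 methoxymethyl 6-[2-(dimethoxymethyl)-6-(methoxymethoxy)-4-methylphenoxy]-2-(methoxymethoxy)-3-(3-methylbut-2-en-1-yl)benzoate
Product: 23 methoxymethyl 6-[2-formyl-6-(methoxymethoxy)-4-methylphenoxy]-2-(methoxymethoxy)-3-(3-methylbut-2-en-1-yl)benzoate
Conditions: PPTS (cat.), acetone/H2O, rt
Reagents that add atoms: water O
Why: Acetal hydrolysis: the electron-rich aryl dimethyl acetal ionises under catalytic PPTS in wet acetone far faster than the MOM ethers or the MOM ester, so only the aldehyde is unmasked.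

Step 13
Reactants: 23 methoxymethyl 6-[2-formyl-6-(methoxymethoxy)-4-methylphenoxy]-2-(methoxymethoxy)-3-(3-methylbut-2-en-1-yl)benzoate
Product: 24 methoxymethyl 6-[2-(hydroxymethyl)-6-(methoxymethoxy)-4-methylphenoxy]-2-(methoxymethoxy)-3-(3-methylbut-2-en-1-yl)benzoate
Conditions: NaBH4, THF/MeOH, 0 °C
Reagents that add atoms: none
Why: Borohydride reduction: NaBH4 reduces the aryl aldehyde at 0 °C and leaves the hindered 2,6-disubstituted MOM ester alone.

Step 14
Reactants: 24 methoxymethyl 6-[2-(hydroxymethyl)-6-(methoxymethoxy)-4-methylphenoxy]-2-(methoxymethoxy)-3-(3-methylbut-2-en-1-yl)benzoate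
Product: 25 methoxymethyl 6-[2-(acetoxymethyl)-6-(methoxymethoxy)-4-methylphenoxy]-2-(methoxymethoxy)-3-(3-methylbut-2-en-1-yl)benzoate
Conditions: Ac2O, pyridine, DMAP (cat.), CH2Cl2, 0 °C to rt
Reagents that add atoms: acetic anhydride CC(=O)OC(C)=O
Why: DMAP-catalysed acylation of the only free hydroxyl group; because the carboxyl group is masked as its MOM ester, no mixed anhydride and no eight-membered lactone can form.

Step 15
Reactants: 25 methoxymethyl 6-[2-(acetoxymethyl)-6-(methoxymethoxy)-4-methylphenoxy]-2-(methoxymethoxy)-3-(3-methylbut-2-en-1-yl)benzoate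
Product: 26 7-O-acetylsecopenicillide C, 6-[2-(acetoxymethyl)-6-hydroxy-4-methylphenoxy]-2-hydroxy-3-(3-methylbut-2-en-1-yl)benzoic acid
Conditions: ZnBr2, n-PrSH, CH2Cl2, 0 °C
Reagents that add atoms: none
Why: Lewis-acid-assisted thiolysis of the O,O-acetals: ZnBr2 activates each methoxymethyl group and the thiol carries it off as the O,S-acetal within minutes at 0 °C, mild enough to spare a primary acetate and an o-prenylphenol while freeing the acid and both phenols in one operation.

**Compound list**
1 | creosol (2-methoxy-4-methylphenol) | COc1cc(C)ccc1O | starting material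
2 | 2-hydroxy-3-methoxy-5-methylbenzaldehyde | COc1cc(C)cc(C=O)c1O | intermediate
3 | 2,3-dihydroxy-5-methylbenzaldehyde | Cc1cc(O)c(O)c(C=O)c1 | intermediate
4 | disodium 3-formyl-5-methylbenzene-1,2-diolate | Cc1cc([O-])c([O-])c(C=O)c1.[Na+].[Na+] | intermediate
5 | 2-hydroxy-3-(methoxymethoxy)-5-methylbenzaldehyde | COCOc1cc(C)cc(C=O)c1O | intermediate
6 | 2-(dimethoxymethyl)-6-(methoxymethoxy)-4-methylphenol | Cc1cc(C(OC)OC)c(O)c(OCOC)c1 | intermediate
7 | catechol (benzene-1,2-diol) | Oc1ccccc1O | starting material
8 | 2-(methoxymethoxy)phenol | COCOc1ccccc1O | intermediate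
9 | 2-(methoxymethoxy)phenyl N,N-diethylcarbamate | CCN(CC)C(=O)Oc1ccccc1OCOC | intermediate
10 | {2-[(diethylcarbamoyl)oxy]-3-(methoxymethoxy)phenyl}lithium | [Li]c1cccc(OCOC)c1OC(=O)N(CC)CC | intermediate
11 | 2-(methoxymethoxy)-6-(trimethylsilyl)phenyl N,N-diethylcarbamate | CCN(CC)C(=O)Oc1c(OCOC)cccc1[Si](C)(C)C | intermediate
12 | prenyl bromide (1-bromo-3-methylbut-2-ene) | CC(C)=CCBr | starting material
13 | {3-[(diethylcarbamoyl)oxy]-2-(methoxymethoxy)-4-(trimethylsilyl)phenyl}lithium | [Li]c1ccc([Si](C)(C)C)c(OC(=O)N(CC)CC)c1OCOC | intermediate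
14 | 2-(methoxymethoxy)-3-(3-methylbut-2-en-1-yl)-6-(trimethylsilyl)phenyl N,N-diethylcarbamate | CC(C)=CCc1ccc([Si](C)(C)C)c(OC(=O)N(CC)CC)c1OCOC | intermediate
15 | 2-(methoxymethoxy)-3-(3-methylbut-2-en-1-yl)-6-(trimethylsilyl)phenol | CC(C)=CCc1ccc([Si](C)(C)C)c(O)c1OCOC | intermediate
16 | 2-(methoxymethoxy)-3-(3-methylbut-2-en-1-yl)-6-(trimethylsilyl)phenyl trifluoromethanesulfonate | CC(C)=CCc1ccc([Si](C)(C)C)c(OS(=O)(=O)C(F)(F)F)c1OCOC | intermediate
17 | carbon dioxide | O=C=O | starting material
18 | potassium 2-(dimethoxymethyl)-6-(methoxymethoxy)-4-methylphenolate | Cc1cc(C(OC)OC)c([O-])c(OCOC)c1.[K+] | intermediate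
19 | 3-(methoxymethoxy)-4-(3-methylbut-2-en-1-yl)benzyne (triple bond C1'–C6') | COCOC1=C(CC=C(C)C)C=CC#C1 | intermediate
20 | {6-[2-(dimethoxymethyl)-6-(methoxymethoxy)-4-methylphenoxy]-2-(methoxymethoxy)-3-(3-methylbut-2-en-1-yl)phenyl}potassium | COCOc1c(CC=C(C)C)ccc(Oc2c(C(OC)OC)cc(C)cc2OCOC)[c-]1.[K+] | intermediate
21 | potassium 6-[2-(dimethoxymethyl)-6-(methoxymethoxy)-4-methylphenoxy]-2-(methoxymethoxy)-3-(3-methylbut-2-en-1-yl)benzoate | COCOc1c(CC=C(C)C)ccc(Oc2c(C(OC)OC)cc(C)cc2OCOC)c1C(=O)[O-].[K+] | intermediate
22 | methoxymethyl 6-[2-(dimethoxymethyl)-6-(methoxymethoxy)-4-methylphenoxy]-2-(methoxymethoxy)-3-(3-methylbut-2-en-1-yl)benzoate | COCOC(=O)c1c(OCOC)c(CC=C(C)C)ccc1Oc1c(C(OC)OC)cc(C)cc1OCOC | intermediate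
23 | methoxymethyl 6-[2-formyl-6-(methoxymethoxy)-4-methylphenoxy]-2-(methoxymethoxy)-3-(3-methylbut-2-en-1-yl)benzoate | COCOC(=O)c1c(OCOC)c(CC=C(C)C)ccc1Oc1c(C=O)cc(C)cc1OCOC | intermediate
24 | methoxymethyl 6-[2-(hydroxymethyl)-6-(methoxymethoxy)-4-methylphenoxy]-2-(methoxymethoxy)-3-(3-methylbut-2-en-1-yl)benzoate | COCOC(=O)c1c(OCOC)c(CC=C(C)C)ccc1Oc1c(CO)cc(C)cc1OCOC | intermediate
25 | methoxymethyl 6-[2-(acetoxymethyl)-6-(methoxymethoxy)-4-methylphenoxy]-2-(methoxymethoxy)-3-(3-methylbut-2-en-1-yl)benzoate | COCOC(=O)c1c(OCOC)c(CC=C(C)C)ccc1Oc1c(COC(C)=O)cc(C)cc1OCOC | intermediate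
26 | 7-O-acetylsecopenicillide C | CC(=O)OCc1cc(C)cc(O)c1Oc1ccc(CC=C(C)C)c(O)c1C(=O)O | target

**Step count and risks**

Total step count: 15. Longest linear sequence: 11 steps (catechol 7 to target 26, steps 5 to 15).

Steps most likely to fail:

Step 11 (Proposed new method). Three processes could defeat it:
- the C1' aryl anion is protonated before it meets CO2;
- the phenoxide is held back as its CO2 adduct and then adds through a carbonate oxygen;
- the phenoxide attacks the sulfur of the triflate before fluoride has released the aryne.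

The fallback uses known chemistry and sets out from 16 and 6. Aryne O-arylation under CsF in MeCN at rt, where the medium protonates the aryl anion, should give 1-(dimethoxymethyl)-3-(methoxymethoxy)-2-[3-(methoxymethoxy)-4-(3-methylbut-2-en-1-yl)phenoxy]-5-methylbenzene F1. s-BuLi/TMEDA in THF at −78 °C should then remove H1', the one ring proton lying between two oxygen directing groups, to give the C1' aryllithium F2. CO2 converts it into the lithium carboxylate F3, and MOMCl added to the same flask brings the route back at 22.

Step 15. The Lewis acid may ionise the benzylic acetate (with capture by thiol), may cyclise the prenyl chain onto the freed C2' hydroxyl, or may leave the ring A MOM ether partly in place. The fallback sets out from 24 and removes the three MOM groups before the acetate exists (2 M aqueous HCl, THF, 40 °C). This should give secopenicillide C, 2-hydroxy-6-[2-hydroxy-6-(hydroxymethyl)-4-methylphenoxy]-3-(3-methylbut-2-en-1-yl)benzoic acid F4. The primary C7 hydroxyl is then acetylated selectively by lipase-catalysed transesterification (vinyl acetate, immobilised Candida antarctica lipase B, THF, rt), which does not acylate phenols or the acid, and the route comes back at 26.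

Step 8. Metalation may go to a silyl methyl group or to the OCH2O carbon instead of C3, s-BuLi may add to the carbamate carbonyl, or the allylation may proceed with allylic transposition. The fallback sets out from 8 and introduces the prenyl group while the MOM ether is the only directing group, bringing in the carbamate afterwards. Silylation (TIPSCl, imidazole, DMF) gives [2-(methoxymethoxy)phenoxy]tri(propan-2-yl)silane F5. n-BuLi/TMEDA in Et2O at 0 °C gives the aryllithium ortho to the MOM ether F6, which with CuBr·SMe2 and 12 gives [2-(methoxymethoxy)-3-(3-methylbut-2-en-1-yl)phenoxy]tri(propan-2-yl)silane F7. TBAF in THF frees 2-(methoxymethoxy)-3-(3-methylbut-2-en-1-yl)phenol F8, and Et2NC(O)Cl/K2CO3 in MeCN gives 2-(methoxymethoxy)-3-(3-methylbut-2-en-1-yl)phenyl N,N-diethylcarbamate F9. s-BuLi/TMEDA at −78 °C lithiates ortho to the carbamate to give the C6 aryllithium F10, and TMSCl returns the route at 14.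

**Further compounds**
F1 | step 11 | 1-(dimethoxymethyl)-3-(methoxymethoxy)-2-[3-(methoxymethoxy)-4-(3-methylbut-2-en-1-yl)phenoxy]-5-methylbenzene | COCOc1cc(Oc2c(C(OC)OC)cc(C)cc2OCOC)ccc1CC=C(C)C
F2 | step 11 | {6-[2-(dimethoxymethyl)-6-(methoxymethoxy)-4-methylphenoxy]-2-(methoxymethoxy)-3-(3-methylbut-2-en-1-yl)phenyl}lithium | [Li]c1c(OCOC)c(CC=C(C)C)ccc1Oc1c(C(OC)OC)cc(C)cc1OCOC
F3 | step 11 | lithium 6-[2-(dimethoxymethyl)-6-(methoxymethoxy)-4-methylphenoxy]-2-(methoxymethoxy)-3-(3-methylbut-2-en-1-yl)benzoate | COCOc1c(CC=C(C)C)ccc(Oc2c(C(OC)OC)cc(C)cc2OCOC)c1C(=O)[O-].[Li+]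
F4 | step 15 | secopenicillide C, 2-hydroxy-6-[2-hydroxy-6-(hydroxymethyl)-4-methylphenoxy]-3-(3-methylbut-2-en-1-yl)benzoic acid | OCc1cc(C)cc(O)c1Oc1ccc(CC=C(C)C)c(O)c1C(=O)O
F5 | step 8 | [2-(methoxymethoxy)phenoxy]tri(propan-2-yl)silane | COCOc1ccccc1O[Si](C(C)C)(C(C)C)C(C)C
F6 | step 8 | {2-(methoxymethoxy)-3-[tri(propan-2-yl)silyloxy]phenyl}lithium | [Li]c1cccc(O[Si](C(C)C)(C(C)C)C(C)C)c1OCOC
F7 | step 8 | [2-(methoxymethoxy)-3-(3-methylbut-2-en-1-yl)phenoxy]tri(propan-2-yl)silane | CC(C)=CCc1cccc(O[Si](C(C)C)(C(C)C)C(C)C)c1OCOC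
F8 | step 8 | 2-(methoxymethoxy)-3-(3-methylbut-2-en-1-yl)phenol | CC(C)=CCc1cccc(O)c1OCOC
F9 | step 8 | 2-(methoxymethoxy)-3-(3-methylbut-2-en-1-yl)phenyl N,N-diethylcarbamate | CCN(CC)C(=O)Oc1cccc(CC=C(C)C)c1OCOC
F10 | step 8 | {2-[(diethylcarbamoyl)oxy]-3-(methoxymethoxy)-4-(3-methylbut-2-en-1-yl)phenyl}lithium | [Li]c1ccc(CC=C(C)C)c(OCOC)c1OC(=O)N(CC)CC
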